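## Retrosynthetic overview

1. Target 17 ⇒ sodium carboxylate 16: the γ-lactone is closed last by intramolecular SN2 at C8 (bromide leaves, inversion); the exo-methylene comes from methylenation of the keto group of α-keto ester 14.
2. 14 ⇒ diene 10 + dienophile 13: one catalytic enantioselective endo Diels–Alder reaction builds the cyclohexene (the only carbocycle) with its tetrasubstituted C5=C10 alkene and sets C6, C7 and C8.
3. 10 ⇒ enal 9 ⇒ aldehyde 5 + acetone ketal 6 (Mukaiyama-type addition, elimination, dienol acetate).
4. 5 ⇒ achiral enal 4 (from ketone 1): C4 is set by organocatalytic transfer hydrogenation.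
5. Ring order: carbocycle first (step 6), lactone second (step 8); both acetates are carried through from 1 and from the dienol acetate, so no protecting-group steps are needed.

Assumption: 1, 2, 6, 11 and 12 are taken as purchasable, eudesmane numbering (C4 side-chain centre; ring C5=C10, C6, C7, C8, C9) is used in the explanations, and the sense of induction of the chiral catalyst in step 2 is taken from its closest analogue (the mirror-image catalyst is used if it proves opposite); the enantiomer of the catalyst in step 6 is chosen so that the ring centres are formed as drawn.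

## Route

Step 1
Reactants: 1 4-oxopentyl acetate; 2 diethyl [2-(cyclohexylamino)ethenyl]phosphonate
Product: 4 (2E/2Z)-6-acetoxy-3-methylhex-2-enal, via unsaturated N-cyclohexyl imine 3 (not isolated)
Conditions: 2, NaH, THF, 0 °C; then 1, 0 → 60 °C; then aq. oxalic acid, rt
Reagents that add atoms: water, O
Why: Horner–Wadsworth–Emmons formyl-olefination of the ketone with the sodium salt of the enamine phosphonate, then hydrolysis of the unsaturated imine, gives the enal; no stereocentre is formed and the E/Z ratio is irrelevant because step 2 is stereoconvergent.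

Step 2
Reactants: 4 (2E/2Z)-6-acetoxy-3-methylhex-2-enal
Product: 5 (S)-6-acetoxy-3-methylhexanal
Conditions: morpholinium salt of (S)-TRIP [(S)-3,3'-bis(2,4,6-triisopropylphenyl)-1,1'-binaphthyl-2,2'-diyl hydrogen phosphate] (20 mol%), Hantzsch ester (diethyl 2,6-dimethyl-1,4-dihydropyridine-3,5-dicarboxylate, 1.1 equiv), 1,4-dioxane, 50 °C
Reagents that add atoms: none
Why: Iminium-ion transfer hydrogenation under asymmetric counteranion-directed catalysis: the E and Z iminium ions equilibrate and the chiral phosphate directs hydride to one face of C4, setting the S centre (about 90% ee expected by analogy with citral to citronellal; the minor antipode becomes a separable diastereomer after step 6).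

Step 3
Reactants: 5 (S)-6-acetoxy-3-methylhexanal; 6 2,2-dimethoxypropane
Product: 9 (4S)-5-formyl-4,6-dimethylhept-5-en-1-yl acetate, via silyl enol ether 7 (not isolated), via methoxy aldehyde 8 (not isolated)
Conditions: iPr2NEt (1.2 equiv), TMSOTf (1.5 equiv), 6 (2 equiv), CH2Cl2, −78 → 0 °C; then DBU, rt
Reagents that add atoms: none
Why: One-pot enol silane formation and Mukaiyama aldol-type addition to the oxocarbenium ion of the ketal, then E1cB loss of methanol, gives the tetrasubstituted enal; C4 is not enolisable and is untouched.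

Step 4
Reactants: 9 (4S)-5-formyl-4,6-dimethylhept-5-en-1-yl acetate
Product: 10 (4S)-5-[(E)-acetoxymethylidene]-4,6-dimethylhept-6-en-1-yl acetate
Conditions: Ac2O, Et3N, DMAP (10 mol%), 80 °C
Reagents that add atoms: acetic anhydride, CC(=O)OC(C)=O
Why: Dienol acetate formation (γ-deprotonation of the s-trans enal and O-acylation) gives the 1-acetoxy diene with OAc trans to the isopropenyl group (1E), the geometry that reacts in the cycloaddition and that delivers the C6 acetate of the target.

Step 5
Reactants: 11 (E)-(2-bromoethenyl)trimethylsilane; 12 allyl chlorooxoacetate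
Product: 13 allyl (E)-4-bromo-2-oxobut-3-enoate
Conditions: AlCl3, CH2Cl2, −78 → −20 °C
Reagents that add atoms: none
Why: Friedel–Crafts-type ipso-acyldesilylation of the vinylsilane (β-silyl cation, loss of Me3SiCl) gives the β-bromovinyl keto ester with retention of the E geometry.

Step 6
Reactants: 10 (4S)-5-[(E)-acetoxymethylidene]-4,6-dimethylhept-6-en-1-yl acetate; 13 allyl (E)-4-bromo-2-oxobut-3-enoate
Product: 14 allyl 2-[(1R,2R,6S)-2-acetoxy-3-[(2S)-5-acetoxypentan-2-yl]-6-bromo-4-methylcyclohex-3-en-1-yl]-2-oxoacetate
Conditions: 3,3'-bis(2,4,6-triisopropylphenyl)-BINOL N-triflylphosphoramide (10 mol%, the enantiomer that delivers 14), 4 Å molecular sieves, toluene, −60 → −30 °C; product used directly in step 7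
Reagents that add atoms: none
Why: Proposed new method: a confined chiral N-triflylphosphoramide should hydrogen-bond/protonate the keto carbonyl of 13 (with a second contact to the adjacent ester carbonyl holding the 1,2-dicarbonyl in the chiral pocket) and lower its LUMO, so that the (1E)-acetoxy diene adds in an asynchronous normal-demand [4+2] with the usual ortho orientation (C6–OAc next to the acyl-bearing C7), endo preference (acyl cis to OAc) and Br trans to the acyl group from the E dienophile, while the catalyst rather than the remote C4 centre selects the faces and fixes C6, C7 and C8 absolutely; the closest known reaction types are chiral N-triflylphosphoramide-catalysed Diels–Alder reactions of vinyl ketones with siloxydienes and chiral-acid-catalysed cycloadditions of β,γ-unsaturated α-keto esters, neither shown for acyloxydienes or β-halovinyl keto esters.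

Step 7
Reactants: 14 allyl 2-[(1R,2R,6S)-2-acetoxy-3-[(2S)-5-acetoxypentan-2-yl]-6-bromo-4-methylcyclohex-3-en-1-yl]-2-oxoacetate
Product: 15 allyl 2-[(1S,2R,6S)-2-acetoxy-3-[(2S)-5-acetoxypentan-2-yl]-6-bromo-4-methylcyclohex-3-en-1-yl]prop-2-enoate
Conditions: Zn, CH2Br2, TiCl4 (reagent preformed in THF), CH2Cl2, 0 °C → rt
Reagents that add atoms: dibromomethane, BrCBr
Why: Takai–Lombardo methylenation: the non-basic zinc/titanium methylene reagent reacts only with the highly electrophilic keto carbonyl (esters and acetates are inert) and does not deprotonate the acidic C7–H, so the three ring centres are kept and the acrylate carbon C13 is installed.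

Step 8
Reactants: 15 allyl 2-[(1S,2R,6S)-2-acetoxy-3-[(2S)-5-acetoxypentan-2-yl]-6-bromo-4-methylcyclohex-3-en-1-yl]prop-2-enoate
Product: 17 1,6-O,O-diacetylbritannilactone, via sodium carboxylate 16 (not isolated)
Conditions: Pd(PPh3)4 (5 mol%), TolSO2Na (1.1 equiv), THF/MeOH, rt; then DMF, 50 °C
Reagents that add atoms: none
Why: Tsuji–Trost deallylation with sulfinate as allyl acceptor frees the carboxylate, which displaces the trans bromide from the trans-diaxial conformer by 5-exo-tet SN2 with inversion at C8, giving the cis-fused α-methylene lactone with O8 cis to C11 and to the C6 acetate (all-cis, 4S,6R,7R,8R).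

## Compound list

1 | 4-oxopentyl acetate | CC(=O)CCCOC(C)=O | starting material
2 | diethyl [2-(cyclohexylamino)ethenyl]phosphonate | CCOP(=O)(OCC)C=CNC1CCCCC1 | starting material
3 | 6-(cyclohexylimino)-4-methylhex-4-en-1-yl acetate (E/Z mixture; not isolated) | CC(=O)OCCCC(C)=CC=NC1CCCCC1 | intermediate
4 | (2E/2Z)-6-acetoxy-3-methylhex-2-enal | CC(=O)OCCCC(C)=CC=O | intermediate
5 | (S)-6-acetoxy-3-methylhexanal [(4S)-4-methyl-6-oxohexyl acetate] | O=CC[C@@H](C)CCCOC(C)=O | intermediate
6 | 2,2-dimethoxypropane | COC(C)(C)OC | starting material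
7 | (4S)-4-methyl-6-(trimethylsilyloxy)hex-5-en-1-yl acetate (E/Z mixture; not isolated) | C[Si](C)(C)OC=C[C@@H](C)CCCOC(C)=O | intermediate
8 | (4S)-5-formyl-6-methoxy-4,6-dimethylheptyl acetate (both C5 epimers; not isolated) | O=CC(C(C)(C)OC)[C@@H](C)CCCOC(C)=O | intermediate
9 | (4S)-5-formyl-4,6-dimethylhept-5-en-1-yl acetate | O=CC(=C(C)C)[C@@H](C)CCCOC(C)=O | intermediate
10 | (4S)-5-[(E)-acetoxymethylidene]-4,6-dimethylhept-6-en-1-yl acetate (1-acetoxy diene; OAc trans to isopropenyl) | C=C(C)/C(=C/OC(C)=O)[C@@H](C)CCCOC(C)=O | intermediate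
11 | (E)-(2-bromoethenyl)trimethylsilane | C[Si](C)(C)/C=C/Br | starting material
12 | allyl chlorooxoacetate | C=CCOC(=O)C(Cl)=O | starting material
13 | allyl (E)-4-bromo-2-oxobut-3-enoate | C=CCOC(=O)C(=O)/C=C/Br | intermediate
14 | allyl 2-[(1R,2R,6S)-2-acetoxy-3-[(2S)-5-acetoxypentan-2-yl]-6-bromo-4-methylcyclohex-3-en-1-yl]-2-oxoacetate (OAc cis to keto ester; Br trans to keto ester) | Br[C@H]1CC(C)=C([C@@H](C)CCCOC(C)=O)[C@H](OC(C)=O)[C@@H]1C(=O)C(=O)OCC=C | intermediate
15 | allyl 2-[(1S,2R,6S)-2-acetoxy-3-[(2S)-5-acetoxypentan-2-yl]-6-bromo-4-methylcyclohex-3-en-1-yl]prop-2-enoate | Br[C@H]1CC(C)=C([C@@H](C)CCCOC(C)=O)[C@H](OC(C)=O)[C@@H]1C(=C)C(=O)OCC=C | intermediate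
16 | sodium 2-[(1S,2R,6S)-2-acetoxy-3-[(2S)-5-acetoxypentan-2-yl]-6-bromo-4-methylcyclohex-3-en-1-yl]prop-2-enoate (not isolated) | Br[C@H]1CC(C)=C([C@@H](C)CCCOC(C)=O)[C@H](OC(C)=O)[C@@H]1C(=C)C(=O)[O-].[Na+] | intermediate
17 | 1,6-O,O-diacetylbritannilactone [(3aR,4R,7aR)-4-acetoxy-5-[(2S)-5-acetoxypentan-2-yl]-6-methyl-3-methylidene-3a,4,7,7a-tetrahydro-1-benzofuran-2(3H)-one] | C=C1C(=O)O[C@@H]2CC(C)=C([C@@H](C)CCCOC(C)=O)[C@H](OC(C)=O)[C@H]12 | target

## Step count and risks

Total step count: 8. Longest linear sequence: 7 (steps 1–4 and 6–8; step 5 makes the dienophile).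

Steps most likely to fail:

1. Step 6 (the proposed new cycloaddition). Possible failures are low enantio- or diastereocontrol, a competing hetero-Diels–Alder mode of the keto ester (oxadiene), or acid-induced loss of the dienyl or allylic acetate. The fallback uses known chemistry, sets out from diene 10 (with dienophile 13) and comes back at 14. The two are simply heated without a chiral catalyst (toluene, 40–60 °C, a trace of BHT), the ordinary thermal Diels–Alder reaction of a 1-acyloxydiene with a β-halovinyl ketone. Because the side-chain centre is already fixed, the endo/ortho adduct forms as two diastereomers, 14 and the ring-diastereomeric bromo keto ester F1 (all three ring centres inverted). These are separated by chromatography and 14 goes on to step 7.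

2. Step 7 (methylenation of a keto ester flanked by a β-bromide and a β-acetate). Possible failures are E1cB loss of HBr or AcOH, or Lewis-acid ionisation of the allylic acetate. The fallback sets out from 14 and comes back at 15 by a Peterson olefination. Me3SiCH2MgCl/CeCl3 (THF, −78 °C; non-basic organocerium conditions) adds to the keto carbonyl to give the β-hydroxysilane F2. BF3·OEt2 (CH2Cl2, −20 °C) then eliminates Me3SiOH to give 15.

3. Step 8 (invertive lactonisation). Possible failures are E2 elimination towards C9 giving a conjugated diene, or ionisation of the allylic acetate by the palladium catalyst. The fallback sets out from diene 10 and comes back at 17; it replaces halide displacement by activation of an alcohol. The silyloxy dienophile allyl (E)-4-(tert-butyldimethylsilyloxy)-2-oxobut-3-enoate F3 is made from 12 and tert-butyldimethyl(vinyloxy)silane (pyridine, CH2Cl2, 0 °C). Cycloaddition with 10 as in step 6 gives the silyloxy keto ester F4, and methylenation as in step 7 gives the silyloxy acrylate F5. Deallylation (Pd(PPh3)4, TolSO2Na) and desilylation (HF·pyridine) give the trans hydroxy acid F6. Mitsunobu lactonisation (PPh3, DIAD, THF, 0 °C) then closes the lactone with inversion at C8 to give 17.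

## Further compounds

F1 | step 6 | allyl 2-[(1S,2S,6R)-2-acetoxy-3-[(2S)-5-acetoxypentan-2-yl]-6-bromo-4-methylcyclohex-3-en-1-yl]-2-oxoacetate (ring-diastereomer of 14) | Br[C@@H]1CC(C)=C([C@@H](C)CCCOC(C)=O)[C@@H](OC(C)=O)[C@H]1C(=O)C(=O)OCC=C
F2 | step 7 | allyl 2-[(1R,2R,6S)-2-acetoxy-3-[(2S)-5-acetoxypentan-2-yl]-6-bromo-4-methylcyclohex-3-en-1-yl]-2-hydroxy-3-(trimethylsilyl)propanoate (both carbinol epimers) | Br[C@H]1CC(C)=C([C@@H](C)CCCOC(C)=O)[C@H](OC(C)=O)[C@@H]1C(O)(C[Si](C)(C)C)C(=O)OCC=C
F3 | step 8 | allyl (E)-4-(tert-butyldimethylsilyloxy)-2-oxobut-3-enoate | C=CCOC(=O)C(=O)/C=C/O[Si](C)(C)C(C)(C)C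
F4 | step 8 | allyl 2-[2-acetoxy-3-[(2S)-5-acetoxypentan-2-yl]-6-(tert-butyldimethylsilyloxy)-4-methylcyclohex-3-en-1-yl]-2-oxoacetate (ring configuration as in 14, silyloxy in place of Br) | CC(C)(C)[Si](C)(C)O[C@H]1CC(C)=C([C@@H](C)CCCOC(C)=O)[C@H](OC(C)=O)[C@@H]1C(=O)C(=O)OCC=C
F5 | step 8 | allyl 2-[2-acetoxy-3-[(2S)-5-acetoxypentan-2-yl]-6-(tert-butyldimethylsilyloxy)-4-methylcyclohex-3-en-1-yl]prop-2-enoate (ring configuration as in 15, silyloxy in place of Br) | CC(C)(C)[Si](C)(C)O[C@H]1CC(C)=C([C@@H](C)CCCOC(C)=O)[C@H](OC(C)=O)[C@@H]1C(=C)C(=O)OCC=C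
F6 | step 8 | 2-[2-acetoxy-3-[(2S)-5-acetoxypentan-2-yl]-6-hydroxy-4-methylcyclohex-3-en-1-yl]prop-2-enoic acid (OH trans to the acrylic acid group, OAc cis to it) | O[C@H]1CC(C)=C([C@@H](C)CCCOC(C)=O)[C@H](OC(C)=O)[C@@H]1C(=C)C(O)=O
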